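## Retrosynthetic overview
1. The 3,4,5-trisubstituted 1-methylcyclohexene is a retro-Diels–Alder product. It comes from an (E)-1-aryl-3-methylbutadiene carrying the formyl-resorcinol ring (9) and an (E)-2,2',4,4'-tetrahydroxychalcone dienophile (4).
2. The diene comes from a mono-Wittig olefination of bis-MOM 4,6-dihydroxyisophthalaldehyde with a methallyl ylide. The chalcone comes from a Claisen–Schmidt condensation of two commercial resorcinol carbonyl compounds.
3. Order of events: protected chalcone and protected diene are made first. The only ring is then formed by the Diels–Alder reaction, which sets all three contiguous stereocenters relative to one another. Global MOM removal follows, and the last step is chiral-phase HPLC to give the single enantiomer.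

**Assumptions**
- 4,6-Dihydroxyisophthalaldehyde is treated as purchasable. Otherwise it is one Duff bis-formylation of resorcinol.
- No cheap chiral-pool compound maps onto this aryl-substituted cyclohexene, and the Diels–Alder of achiral partners gives a racemate. The given enantiomer is therefore isolated by preparative chiral-stationary-phase HPLC in the last step. Absolute configuration is assigned by ECD or optical rotation against calculated or authentic data.

## Route

**Step 1**
Reactants: 1 (2,4-dihydroxybenzaldehyde), 2 (2,4-dihydroxyacetophenone)
Product: 3 ((E)-2,2',4,4'-tetrahydroxychalcone)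
Conditions: KOH, EtOH/H2O, 0 °C to rt, 72 h; then aq. HCl to pH 3
Reagents that add atoms: none
Why: Claisen–Schmidt (crossed aldol/dehydration) works because the aldehyde cannot enolize, and the E-enone is the thermodynamic product.

**Step 2**
Reactants: 3
Product: 4 ((E)-1-[2-hydroxy-4-(methoxymethoxy)phenyl]-3-[2,4-bis(methoxymethoxy)phenyl]prop-2-en-1-one)
Conditions: MOMCl (3.6 equiv), iPr2NEt, CH2Cl2, 0 °C to rt
Reagents that add atoms: chloromethyl methyl ether (MOMCl), COCCl
Why: The three non-chelated phenols are alkylated under mild base, while the 2'-OH is locked in an O–H···O=C hydrogen bond and stays free. This is a chemoselective O-alkylation (MOM protection).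

**Step 3**
Reactants: 5 (4,6-dihydroxyisophthalaldehyde)
Product: 6 (4,6-bis(methoxymethoxy)benzene-1,3-dicarbaldehyde)
Conditions: NaH (2.4 equiv), DMF, 0 °C; then MOMCl, 0 °C to rt
Reagents that add atoms: MOMCl, COCCl
Why: The chelated phenoxides are alkylated. Protection is needed so the next step does not consume base on free phenols and the aldehydes stay electrophilic.

**Step 4**
Reactants: 6; 7 ((2-methylallyl)triphenylphosphonium chloride)
Product: 8 (2,4-bis(methoxymethoxy)-5-(3-methylbuta-1,3-dien-1-yl)benzaldehyde, E/Z mixture)
Conditions: 7 (0.9 equiv), KOtBu (0.9 equiv), THF, 0 °C to rt; recover unreacted 6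
Reagents that add atoms: none (the C4 unit comes from reactant 7)
Why: Wittig olefination. The two aldehydes of 6 are equivalent, and the product aldehyde is deactivated by the new conjugated donor diene, so mono-olefination predominates.

**Step 5**
Reactants: 8
Product: 9 ((E)-2,4-bis(methoxymethoxy)-5-(3-methylbuta-1,3-dien-1-yl)benzaldehyde)
Conditions: PhSSPh (10 mol%), toluene, visible light, rt, 2 h
Reagents that add atoms: none
Why: Thiyl-radical-mediated Z→E isomerization funnels the mixture to the thermodynamic (E)-diene, which is the geometry needed for the Diels–Alder reaction.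

**Step 6**
Reactants: 4 (1 equiv); 9 (2 equiv)
Product: 10 (rac-[(1R*,2R*,6S*)-2-(5-formyl-2,4-bis(methoxymethoxy)phenyl)-6-(2,4-bis(methoxymethoxy)phenyl)-4-methylcyclohex-3-en-1-yl][2-hydroxy-4-(methoxymethoxy)phenyl]methanone)
Conditions: toluene (0.5 M), BHT (10 mol%), 150 °C, sealed tube, 72 h; silica chromatography to separate diastereomers
Reagents that add atoms: none (BHT is only a radical inhibitor)
Why: Intermolecular Diels–Alder. The 1-aryl (donor) and 2-methyl (donor) groups on the diene both direct the CH2 terminus to the chalcone β-carbon, giving the "ortho/para" regiochemistry (aryl next to the carbon bearing the aroyl). E,E-geometry keeps the aroyl trans to the β-aryl group. The exo-aroyl diastereomer has aroyl trans to both aryls and the two aryls cis, which is the all-equatorial target relative configuration; it is isolated from the endo diastereomers by chromatography, giving the racemate.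

**Step 7**
Reactants: 10
Product: 11 (rac-target; all six phenols free)
Conditions: 3 M aq. HCl, THF/MeOH (1:2), 40 °C, 8 h
Reagents that add atoms: none
Why: Acidolysis of the five aryl MOM acetals. The stereocenters are not touched; any C-1 epimer formed by enolization is separable in the next step.

**Step 8**
Reactants: 11
Product: 12 (target, single enantiomer)
Conditions: preparative chiral-phase HPLC (amylose tris(3,5-dimethylphenylcarbamate) column, MeCN/H2O/0.1% HCO2H); collect the enantiomer matching the given configuration
Reagents that add atoms: none
Why: Physical separation of the enantiomers on a chiral stationary phase, with no chemical modification, so no stereocenter is altered.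

## Compound list
1 | 2,4-dihydroxybenzaldehyde | O=Cc1ccc(O)cc1O | starting material
2 | 2,4-dihydroxyacetophenone | CC(=O)c1ccc(O)cc1O | starting material
3 | (E)-2,2',4,4'-tetrahydroxychalcone | O=C(/C=C/c1ccc(O)cc1O)c1ccc(O)cc1O | intermediate
4 | (E)-2'-hydroxy-2,4,4'-tris(MOM-oxy)chalcone | COCOc1ccc(/C=C/C(=O)c2ccc(OCOC)cc2O)c(OCOC)c1 | intermediate
5 | 4,6-dihydroxyisophthalaldehyde | O=Cc1cc(C=O)c(O)cc1O | starting material
6 | 4,6-bis(MOM-oxy)isophthalaldehyde | O=Cc1cc(C=O)c(OCOC)cc1OCOC | intermediate
7 | (2-methylallyl)triphenylphosphonium chloride | CC(=C)C[P+](c1ccccc1)(c1ccccc1)c1ccccc1.[Cl-] | starting material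
8 | 2,4-bis(MOM-oxy)-5-(3-methylbuta-1,3-dienyl)benzaldehyde, E/Z | O=Cc1cc(C=CC(C)=C)c(OCOC)cc1OCOC | intermediate
9 | (E)-isomer of 8 | O=Cc1cc(/C=C/C(C)=C)c(OCOC)cc1OCOC | intermediate
10 | rac-Diels–Alder adduct (enantiomer drawn) | CC1=C[C@@H](c2cc(C=O)c(OCOC)cc2OCOC)[C@H](C(=O)c2ccc(OCOC)cc2O)[C@@H](c2ccc(OCOC)cc2OCOC)C1 | intermediate
11 | rac-target (enantiomer drawn) | CC1=C[C@@H](c2cc(C=O)c(O)cc2O)[C@H](C(=O)c2ccc(O)cc2O)[C@@H](c2ccc(O)cc2O)C1 | intermediate
12 | [(1R,2R,6S)-2-(5-formyl-2,4-dihydroxyphenyl)-6-(2,4-dihydroxyphenyl)-4-methylcyclohex-3-en-1-yl](2,4-dihydroxyphenyl)methanone | CC1=C[C@@H](c2cc(C=O)c(O)cc2O)[C@H](C(=O)c2ccc(O)cc2O)[C@@H](c2ccc(O)cc2O)C1 | target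

## Totals
Total steps: 8. Longest linear sequence: 6 (steps 3, 4, 5, 6, 7, 8, counting from 5).

**Three steps most likely to fail**
1. **Step 6 (Diels–Alder).** The E-chalcone is a sluggish dienophile, and the exo-aroyl diastereomer may be the minor adduct.
   - Fallback: change the dienophile to a Me2AlCl-activated (E)-2,4-bis(MOM-oxy)cinnamoyl Weinreb amide, which reacts faster and at lower temperature. Separate the exo adduct, then add the aryllithium from 1-bromo-2,4-bis(MOM-oxy)benzene to form the aryl ketone.
2. **Step 4 (statistical mono-Wittig).** Yield is limited, and some bis-olefination occurs.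
   - Fallback: couple 5-bromo-2,4-bis(MOM-oxy)benzaldehyde (from 2,4-dihydroxybenzaldehyde by NBS bromination and MOM protection) with (E)-3-methylbuta-1,3-dienyl-Bpin under Suzuki conditions. The boronate comes from hydroboration of 2-methylbut-1-en-3-yne. This gives the E-diene directly.
3. **Step 7 (global MOM removal).** Acid can hydrate or cyclize the trisubstituted alkene onto an ortho-phenol, epimerize C-1, or acetalize the aldehyde.
   - Fallback: protect the phenols as allyl ethers instead of MOM (allyl bromide, K2CO3) and remove them at the end with Pd(PPh3)4 and a soft nucleophile under near-neutral conditions.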